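**Plan**

1. Numbering: ring C1 (C=O), C2 (allyl), C3, C4 (quaternary C–OMe), C5 (C–OMe), C6; C7 is the side-chain CHMe. The retrosynthesis first removes the O-methyl group at C4, then cuts the ring bond C3–C4. C4 is a tertiary allylic carbinol carbon lying between the ring vinyl carbons C3 and C5, so it can be made from a C4 ketone attacked by an alkenyl metal at C3.
2. The open-chain precursor is a cis-2-methoxy-ene-1,4-dione (carbonyls C1 and C4) carrying a (Z)-alkenyl boronate at C3. It is folded back into a 3-methoxyfuran whose two α-carbons are C1 and C4. Further cuts are C1–C2 (cross-coupling), C4–C5 (acylation of lithiated methoxyallene) and C7–CH2Ar (auxiliary alkylation).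
3. Forward order: benzylic bromide plus propionyl imide, (R)-Weinreb amide, allenyl ketone, furan (temporary ring), coupling with the bromoboration product of pent-1-en-4-yne, opening of the furan with singlet oxygen, closure of the six-membered ring by rhodium, O-methylation.
4. Stereochemistry: C7 comes from the oxazolidinone auxiliary and C4 from the chiral rhodium catalyst. The (Z)-boronate comes from syn-bromoboration and a stereoretentive coupling, and the cis ene-dione geometry from the furan ring.

Key step: step 9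

Assumption: the sense of induction of the bisphosphine at C4 cannot be assigned in advance. The route is written for whichever ligand antipode delivers the alkenyl group to the Re face of the C4 carbonyl.

**Route**

Step 1
Reactants: 1 (4S)-4-benzyl-3-propanoyl-1,3-oxazolidin-2-one; 2 4-(bromomethyl)-1,2-dimethoxybenzene
Product: 4 (4S)-4-benzyl-3-[(2R)-3-(3,4-dimethoxyphenyl)-2-methylpropanoyl]-1,3-oxazolidin-2-one, via sodium (Z)-enolate 3 (not isolated)
Conditions: NaN(SiMe3)2, THF, −78 °C; then 2, −78 to −20 °C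
Reagents that add atoms: none
Why: Evans asymmetric alkylation, in which the chelated sodium (Z)-enolate is benzylated on the face opposite the C4 benzyl group of the auxiliary, which should set C7 as (R).

Step 2
Reactants: 4 (4S)-4-benzyl-3-[(2R)-3-(3,4-dimethoxyphenyl)-2-methylpropanoyl]-1,3-oxazolidin-2-one
Product: 6 (2R)-3-(3,4-dimethoxyphenyl)-2-methylpropanoic acid, via lithium peroxycarboxylate 5 (not isolated)
Conditions: LiOH, 30% H2O2, THF/H2O (3:1), 0 °C; then aq. Na2SO3; HCl to pH 2
Reagents that add atoms: hydrogen peroxide, OO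
Why: Hydroperoxide cleavage of an N-acyloxazolidinone attacks the exocyclic carbonyl selectively and does not touch the α-stereocentre, and sulfite reduces the peracid salt to the acid.

Step 3
Reactants: 6 (2R)-3-(3,4-dimethoxyphenyl)-2-methylpropanoic acid
Product: 8 (2R)-3-(3,4-dimethoxyphenyl)-N-methoxy-N,2-dimethylpropanamide, via acyl imidazole 7 (not isolated)
Conditions: CDI, CH2Cl2, 23 °C; then MeNH(OMe)·HCl, 23 °C
Reagents that add atoms: N,O-dimethylhydroxylamine hydrochloride, CNOC.Cl
Why: Carbonyldiimidazole activation followed by aminolysis is a standard Weinreb amide synthesis, and an α-alkyl acyl imidazole should not racemise under these neutral conditions.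

Step 4
Reactants: 8 (2R)-3-(3,4-dimethoxyphenyl)-N-methoxy-N,2-dimethylpropanamide; 9 methoxyallene
Product: 11 (5R)-6-(3,4-dimethoxyphenyl)-3-methoxy-5-methylhexa-1,2-dien-4-one, via 1-lithio-1-methoxyallene 10 (not isolated)
Conditions: 9, n-BuLi, THF, −40 °C; then 8, −78 to −40 °C; aq. NH4Cl
Reagents that add atoms: none
Why: Acylation of an α-lithiated alkoxyallene by a Weinreb amide stops at the ketone because the chelated tetrahedral adduct survives until the quench, which forms the C4–C5 bond and brings in C5 with its methoxy group, C6 and C1.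

Step 5
Reactants: 11 (5R)-6-(3,4-dimethoxyphenyl)-3-methoxy-5-methylhexa-1,2-dien-4-one
Product: 12 2-[(2R)-1-(3,4-dimethoxyphenyl)propan-2-yl]-3-methoxyfuran
Conditions: AgNO3 (10 mol %), acetone, 23 °C, dark; filtration through basic alumina
Reagents that add atoms: none
Why: Cycloisomerisation of an allenyl ketone to a furan under monovalent silver catalysis, in which the carbonyl oxygen attacks the metal-activated terminal allene carbon (5-endo) and proton transfer aromatises the ring, so that C1 and C4 become the two furan α-carbons and are locked cis.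

Step 6
Reactants: 13 pent-1-en-4-yne
Product: 15 2-[(1Z)-2-bromopenta-1,4-dien-1-yl]-4,4,5,5-tetramethyl-1,3,2-dioxaborolane, via alkenyldibromoborane 14 (not isolated)
Conditions: BBr3, CH2Cl2, −78 °C; then pinacol, −78 to 23 °C
Reagents that add atoms: boron tribromide, BrB(Br)Br; pinacol, CC(C)(O)C(C)(C)O
Why: Bromoboration of a terminal alkyne is a syn addition that places boron on the terminal carbon (C3) and bromine on the internal carbon (C2), the alkyne should react well ahead of the isolated alkene at −78 °C, and pinacol traps the (Z)-adduct before it can isomerise.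

Step 7
Reactants: 12 2-[(2R)-1-(3,4-dimethoxyphenyl)propan-2-yl]-3-methoxyfuran; 15 2-[(1Z)-2-bromopenta-1,4-dien-1-yl]-4,4,5,5-tetramethyl-1,3,2-dioxaborolane
Product: 18 2-[(1Z)-2-{5-[(2R)-1-(3,4-dimethoxyphenyl)propan-2-yl]-4-methoxyfuran-2-yl}penta-1,4-dien-1-yl]-4,4,5,5-tetramethyl-1,3,2-dioxaborolane, via 5-lithiofuran 16 (not isolated), via furylzinc chloride 17 (not isolated)
Conditions: 12, n-BuLi, THF, −78 to 0 °C; ZnCl2, 0 to 23 °C; then 15, Pd(P(t-Bu)3)2 (2 mol %), THF, 23 °C
Reagents that add atoms: none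
Why: The furan is lithiated at its only free α-position (the future C1), and Negishi coupling of the derived zinc reagent under zerovalent palladium catalysis should take place at the C–Br bond with retention of geometry while the pinacol boronate stays intact in the base-free medium, so boron ends up cis to C1.

Step 8
Reactants: 18 2-[(1Z)-2-{5-[(2R)-1-(3,4-dimethoxyphenyl)propan-2-yl]-4-methoxyfuran-2-yl}penta-1,4-dien-1-yl]-4,4,5,5-tetramethyl-1,3,2-dioxaborolane
Product: 20 (2R,4E,7Z)-1-(3,4-dimethoxyphenyl)-4-methoxy-2-methyl-7-(prop-2-en-1-yl)-8-(4,4,5,5-tetramethyl-1,3,2-dioxaborolan-2-yl)octa-4,7-diene-3,6-dione, via furan endoperoxide 19 (not isolated)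
Conditions: O2, tetraphenylporphyrin (cat.), visible light, CH2Cl2, −78 °C; then Me2S, −78 to 0 °C
Reagents that add atoms: dioxygen, O=O
Why: [4+2] photooxygenation of a 2,5-disubstituted furan with singlet oxygen followed by sulfide reduction of the endoperoxide is the classical entry to cis-ene-1,4-diones, the electron-rich methoxyfuran should react far faster than the monosubstituted alkene, the alkenyl boronate or the arene, and the ring origin guarantees that the C1 and C4 carbonyls are cis.

Step 9
Reactants: 20 (2R,4E,7Z)-1-(3,4-dimethoxyphenyl)-4-methoxy-2-methyl-7-(prop-2-en-1-yl)-8-(4,4,5,5-tetramethyl-1,3,2-dioxaborolan-2-yl)octa-4,7-diene-3,6-dione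
Product: 21 (4R)-4-[(2R)-1-(3,4-dimethoxyphenyl)propan-2-yl]-4-hydroxy-5-methoxy-2-(prop-2-en-1-yl)cyclohexa-2,5-dien-1-one
Conditions: [Rh(OH)(binap)]2 (3 mol %, enantiomer that gives the (4R) product), 1,4-dioxane/H2O (10:1), 40 °C, degassed
Reagents that add atoms: none
Why: The hydroxo complex of monovalent rhodium transmetalates the alkenyl pinacol boronate without added base to give an alkenylrhodium at C3, the C4 carbonyl coordinates and inserts into the Rh–C bond, and water protonates the rhodium alkoxide to release 21 and regenerate Rh–OH. The closest known reaction type is the rhodium-catalysed enantioselective intramolecular 1,2-addition of aryl and alkenyl boron reagents to tethered ketones. The six-membered ring closes by C3–C4 bond formation in a 6-exo-trig mode at the carbonyl carbon, with the cis double bonds C2=C3 and C5=C6 holding the two reacting ends next to each other. The new stereocentre C4 is controlled by the chiral bisphosphine, which has to deliver the alkenyl group to the Re face of the C4 carbonyl, against the weak Felkin preference of the adjacent C7 centre. Chemoselectivity for 1,2-addition is secured by geometry, since attack at C5 would be a 5-endo closure and attack at C6 would give a four-membered ring, and the neutral medium should leave the enolisable C7 centre unchanged.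

Step 10
Reactants: 21 (4R)-4-[(2R)-1-(3,4-dimethoxyphenyl)propan-2-yl]-4-hydroxy-5-methoxy-2-(prop-2-en-1-yl)cyclohexa-2,5-dien-1-one
Product: 23 (4R)-4-[(2R)-1-(3,4-dimethoxyphenyl)propan-2-yl]-4,5-dimethoxy-2-(prop-2-en-1-yl)cyclohexa-2,5-dien-1-one, via sodium alkoxide 22 (not isolated)
Conditions: NaH, THF/DMF (4:1), 0 °C; then MeI, 0 to 23 °C
Reagents that add atoms: iodomethane, CI
Why: Williamson etherification of the tertiary quinol alkoxide with excess iodomethane, in which the cross-conjugated dienone offers no competing enolisable position and neither C4 nor C7 is touched.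

**Compound list**

1 | (4S)-4-benzyl-3-propanoyl-1,3-oxazolidin-2-one | CCC(=O)N1[C@@H](Cc2ccccc2)COC1=O | starting material
2 | 4-(bromomethyl)-1,2-dimethoxybenzene | COc1ccc(CBr)cc1OC | starting material
3 | sodium (Z)-enolate of 1 | [Na+].C/C=C(\[O-])N1[C@@H](Cc2ccccc2)COC1=O | intermediate
4 | (4S)-4-benzyl-3-[(2R)-3-(3,4-dimethoxyphenyl)-2-methylpropanoyl]-1,3-oxazolidin-2-one | O=C([C@H](C)Cc1ccc(OC)c(OC)c1)N1[C@@H](Cc2ccccc2)COC1=O | intermediate
5 | lithium (2R)-3-(3,4-dimethoxyphenyl)-2-methylpropaneperoxoate | [Li+].[O-]OC(=O)[C@H](C)Cc1ccc(OC)c(OC)c1 | intermediate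
6 | (2R)-3-(3,4-dimethoxyphenyl)-2-methylpropanoic acid | OC(=O)[C@H](C)Cc1ccc(OC)c(OC)c1 | intermediate
7 | 1-[(2R)-3-(3,4-dimethoxyphenyl)-2-methylpropanoyl]imidazole | O=C([C@H](C)Cc1ccc(OC)c(OC)c1)n1ccnc1 | intermediate
8 | (2R)-3-(3,4-dimethoxyphenyl)-N-methoxy-N,2-dimethylpropanamide | CON(C)C(=O)[C@H](C)Cc1ccc(OC)c(OC)c1 | intermediate
9 | methoxyallene (1-methoxypropa-1,2-diene) | COC=C=C | starting material
10 | 1-lithio-1-methoxypropa-1,2-diene | [Li]C(OC)=C=C | intermediate
11 | (5R)-6-(3,4-dimethoxyphenyl)-3-methoxy-5-methylhexa-1,2-dien-4-one | C=C=C(OC)C(=O)[C@H](C)Cc1ccc(OC)c(OC)c1 | intermediate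
12 | 2-[(2R)-1-(3,4-dimethoxyphenyl)propan-2-yl]-3-methoxyfuran | COc1ccoc1[C@H](C)Cc1ccc(OC)c(OC)c1 | intermediate
13 | pent-1-en-4-yne | C=CCC#C | starting material
14 | dibromo[(1Z)-2-bromopenta-1,4-dien-1-yl]borane | C=CC/C(Br)=C/B(Br)Br | intermediate
15 | 2-[(1Z)-2-bromopenta-1,4-dien-1-yl]-4,4,5,5-tetramethyl-1,3,2-dioxaborolane | C=CC/C(Br)=C/B1OC(C)(C)C(C)(C)O1 | intermediate
16 | {5-[(2R)-1-(3,4-dimethoxyphenyl)propan-2-yl]-4-methoxyfuran-2-yl}lithium | [Li]c1cc(OC)c(o1)[C@H](C)Cc1ccc(OC)c(OC)c1 | intermediate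
17 | chloro{5-[(2R)-1-(3,4-dimethoxyphenyl)propan-2-yl]-4-methoxyfuran-2-yl}zinc | Cl[Zn]c1cc(OC)c(o1)[C@H](C)Cc1ccc(OC)c(OC)c1 | intermediate
18 | 2-[(1Z)-2-{5-[(2R)-1-(3,4-dimethoxyphenyl)propan-2-yl]-4-methoxyfuran-2-yl}penta-1,4-dien-1-yl]-4,4,5,5-tetramethyl-1,3,2-dioxaborolane | C=CC/C(=C/B1OC(C)(C)C(C)(C)O1)c1cc(OC)c(o1)[C@H](C)Cc1ccc(OC)c(OC)c1 | intermediate
19 | 2,3,7-trioxabicyclo[2.2.1]hept-5-ene endoperoxide of 18 (both bridgehead-epimeric forms) | C=CC/C(=C/B1OC(C)(C)C(C)(C)O1)C12OOC(O1)(C(OC)=C2)[C@H](C)Cc1ccc(OC)c(OC)c1 | intermediate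
20 | (2R,4E,7Z)-1-(3,4-dimethoxyphenyl)-4-methoxy-2-methyl-7-(prop-2-en-1-yl)-8-(4,4,5,5-tetramethyl-1,3,2-dioxaborolan-2-yl)octa-4,7-diene-3,6-dione | C=CC/C(=C/B1OC(C)(C)C(C)(C)O1)C(=O)/C=C(OC)\C(=O)[C@H](C)Cc1ccc(OC)c(OC)c1 | intermediate
21 | (4R)-4-[(2R)-1-(3,4-dimethoxyphenyl)propan-2-yl]-4-hydroxy-5-methoxy-2-(prop-2-en-1-yl)cyclohexa-2,5-dien-1-one | C=CCC1=C[C@](O)([C@H](C)Cc2ccc(OC)c(OC)c2)C(OC)=CC1=O | intermediate
22 | sodium alkoxide of 21 | [Na+].C=CCC1=C[C@]([O-])([C@H](C)Cc2ccc(OC)c(OC)c2)C(OC)=CC1=O | intermediate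
23 | (4R)-4-[(2R)-1-(3,4-dimethoxyphenyl)propan-2-yl]-4,5-dimethoxy-2-(prop-2-en-1-yl)cyclohexa-2,5-dien-1-one | C=CCC1=C[C@](OC)([C@H](C)Cc2ccc(OC)c(OC)c2)C(OC)=CC1=O | target

**Step count and risks**

Total step count: 10. Longest linear sequence: 9 steps (steps 1 to 5 and 7 to 10, from 1); step 6 is a one-step side branch.

Steps most likely to fail:

1. Step 9. The process at risk is facial selection at the C4 carbonyl, where the ligand has to overrule the Felkin preference of C7; protodeboronation of the electron-poor alkenyl boronate is a secondary loss. The fallback sets out from 21, taken as whatever mixture of C4 epimers the cyclisation delivers, and comes back to the route at 23. Reduction with Zn in AcOH aromatises both epimers with loss of the C4 hydroxyl to the single phenol 5-methoxy-4-[(2R)-1-(3,4-dimethoxyphenyl)propan-2-yl]-2-(prop-2-en-1-yl)phenol F1. Oxidative dearomatisation of F1 with PhI(OAc)2 in MeOH at 0 °C should add methanol para to the phenol oxygen and give 23 together with its C4 epimer (4S)-4-[(2R)-1-(3,4-dimethoxyphenyl)propan-2-yl]-4,5-dimethoxy-2-(prop-2-en-1-yl)cyclohexa-2,5-dien-1-one F2. The two are diastereomers and should be separable by chromatography, and F2 is returned to F1 by the same zinc reduction. The C4 configuration then rests on separation and recycling instead of catalyst control.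

2. Step 8. The process at risk is chemoselectivity of the photooxygenation: singlet oxygen may attack the exocyclic furan–alkene diene or the C–B bond, and the cis ene-dione may isomerise or be over-oxidised. The fallback sets out from 18 and comes back at 20. Electrophilic oxidation with NBS and NaHCO3 in MeOH at −40 °C (Clauson-Kaas-type 2,5-dimethoxylation) should give the masked ene-dione 2-[(1Z)-2-{5-[(2R)-1-(3,4-dimethoxyphenyl)propan-2-yl]-2,4,5-trimethoxy-2,5-dihydrofuran-2-yl}penta-1,4-dien-1-yl]-4,4,5,5-tetramethyl-1,3,2-dioxaborolane F3 as a mixture of ketal epimers that can be isolated. Mild hydrolysis of the two ketal centres (wet silica gel or dilute oxalic acid in acetone/H2O, 0 °C) should then release 20 with the cis geometry fixed by the ring.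

3. Step 5. The process at risk is loss of the electrophilic methoxyallenyl ketone through oligomerisation or conjugate addition before ring closure, or acid-triggered hydrolysis of the methoxyfuran during isolation. The fallback sets out from 8, bypasses 11 and comes back at 12. Reduction of 8 with (i-Bu)2AlH in THF at −78 °C gives (2R)-3-(3,4-dimethoxyphenyl)-2-methylpropanal F4, which is used at once to limit epimerisation. Addition of 1-lithio-1-methoxyallene 10 gives (5R)-6-(3,4-dimethoxyphenyl)-3-methoxy-5-methylhexa-1,2-dien-4-ol F5 as both carbinol epimers. A 5-endo cyclisation with AuCl and pyridine in CH2Cl2 (or KOt-Bu in DMSO) gives 2-[(2R)-1-(3,4-dimethoxyphenyl)propan-2-yl]-3-methoxy-2,5-dihydrofuran F6. Dehydrogenation of F6 with DDQ in dry CH2Cl2 removes the carbinol-derived stereocentre and should deliver furan 12.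

**Further compounds**

F1 | step 9 | 5-methoxy-4-[(2R)-1-(3,4-dimethoxyphenyl)propan-2-yl]-2-(prop-2-en-1-yl)phenol | C=CCc1cc([C@H](C)Cc2ccc(OC)c(OC)c2)c(OC)cc1O
F2 | step 9 | (4S)-4-[(2R)-1-(3,4-dimethoxyphenyl)propan-2-yl]-4,5-dimethoxy-2-(prop-2-en-1-yl)cyclohexa-2,5-dien-1-one | C=CCC1=C[C@@](OC)([C@H](C)Cc2ccc(OC)c(OC)c2)C(OC)=CC1=O
F3 | step 8 | 2-[(1Z)-2-{5-[(2R)-1-(3,4-dimethoxyphenyl)propan-2-yl]-2,4,5-trimethoxy-2,5-dihydrofuran-2-yl}penta-1,4-dien-1-yl]-4,4,5,5-tetramethyl-1,3,2-dioxaborolane | C=CC/C(=C/B1OC(C)(C)C(C)(C)O1)C1(OC)OC(OC)(C(OC)=C1)[C@H](C)Cc1ccc(OC)c(OC)c1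
F4 | step 5 | (2R)-3-(3,4-dimethoxyphenyl)-2-methylpropanal | O=C[C@H](C)Cc1ccc(OC)c(OC)c1
F5 | step 5 | (5R)-6-(3,4-dimethoxyphenyl)-3-methoxy-5-methylhexa-1,2-dien-4-ol | C=C=C(OC)C(O)[C@H](C)Cc1ccc(OC)c(OC)c1
F6 | step 5 | 2-[(2R)-1-(3,4-dimethoxyphenyl)propan-2-yl]-3-methoxy-2,5-dihydrofuran | COC1=CCOC1[C@H](C)Cc1ccc(OC)c(OC)c1
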